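**Assumptions (one line each)**
- (DHQD)2AQN is assumed to open the meso anhydride to the (2R,3S) half-ester (quinidine-type sense, by analogy with other cis-succinic anhydrides); if the sense is reversed, use (DHQ)2AQN and nothing else changes.
- 1-(Benzyloxy)-4-bromo-2-methoxybenzene is taken as purchased (otherwise one extra step: 4-bromo-2-methoxyphenol, BnBr, K2CO3).

**Retrosynthetic overview**
1. Target ⇒ global O-debenzylation of a threo (7''S,8''S) alcohol ⇐ Felkin–Anh reduction of an (S)-α-aryloxy aryl ketone.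
2. That ketone ⇐ aryl Grignard + Weinreb amide ⇐ Mitsunobu etherification (inversion) of the ring-B phenol with methyl (R)-lactate, which sets C8''.
3. Ring-B phenol (unsymmetrical "meso-type" dibenzylbutane, 8S,8'R) ⇐ two sequential aryl-ketone formations and deoxygenations on a 2,3-dimethylsuccinic half-ester.
4. Half-ester ⇐ catalytic enantioselective methanolysis of meso-2,3-dimethylsuccinic anhydride, which sets C8 and C8' in one step.
5. No rings are constructed: the three arenes are bought as aryl bromides and attached in the order ring A (acid end), ring B (ester end), ring C (lactate end).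

**Route**

Step 1
Reactants: 1, meso-2,3-dimethylsuccinic acid
Product: 2, cis-3,4-dimethyloxolane-2,5-dione (meso anhydride)
Conditions: AcCl (neat), reflux, 2 h; evaporate
Reagents that add atoms: none
Why: Cyclodehydration of a 1,4-diacid without base keeps the cis (meso) relationship of the two methyl-bearing carbons.

Step 2
Reactants: 2; 3, methanol
Product: 4, (2R,3S)-4-methoxy-2,3-dimethyl-4-oxobutanoic acid
Conditions: (DHQD)2AQN (8 mol %), MeOH (10 equiv), Et2O, −20 °C
Reagents that add atoms: methanol, CO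
Why: Cinchona-alkaloid-catalysed desymmetrising alcoholysis of a meso anhydride selects one enantiotopic carbonyl, fixing both methyl stereocentres (future C8 and C8') at once.

Step 3
Reactants: 4; 5, 1-(benzyloxy)-4-bromo-2-methoxybenzene
Product: 6, methyl (2S,3R)-4-[4-(benzyloxy)-3-methoxyphenyl]-2,3-dimethyl-4-oxobutanoate
Conditions: (COCl)2, cat. DMF, CH2Cl2, 0 °C→rt; then ArZnCl (from 5: n-BuLi, THF, −78 °C; ZnCl2), Pd(PPh3)4 (5 mol %), THF, 0 °C→rt
Reagents that add atoms: aryl bromide 5 (as its arylzinc), COc1cc(Br)ccc1OCc1ccccc1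
Why: Negishi acylation of the acid chloride is neutral and chemoselective, so the methyl ester and the α-stereocentre survive (no amine base, no ketene).

Step 4
Reactants: 6
Product: 7, methyl (2S,3S)-4-[4-(benzyloxy)-3-methoxyphenyl]-2,3-dimethylbutanoate
Conditions: Et3SiH (4 equiv), TFA/CH2Cl2, 0 °C→rt
Reagents that add atoms: none
Why: Ionic hydrogenation takes the electron-rich aryl ketone to ArCH2 via the benzylic cation while the benzyl ether and ester are retained; no bond at a stereocentre is touched.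

Step 5
Reactants: 7; 8, N,O-dimethylhydroxylamine hydrochloride
Product: 9, (2S,3S)-4-[4-(benzyloxy)-3-methoxyphenyl]-N-methoxy-N,2,3-trimethylbutanamide
Conditions: MeNHOMe·HCl, i-PrMgCl, THF, −20→0 °C
Reagents that add atoms: N,O-dimethylhydroxylamine hydrochloride, CNOC.Cl
Why: Direct ester-to-Weinreb-amide aminolysis by the magnesium amide is weakly basic and does not epimerise the α-methyl centre.

Step 6
Reactants: 10, 4-bromo-2,6-dimethoxyphenol; 11, 4-methoxybenzyl chloride
Product: 12, 5-bromo-1,3-dimethoxy-2-[(4-methoxybenzyl)oxy]benzene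
Conditions: K2CO3, cat. TBAI, DMF, 50 °C
Reagents that add atoms: 4-methoxybenzyl chloride, COc1ccc(CCl)cc1
Why: Williamson etherification masks the ring-B phenol with a group that survives aryllithium chemistry and is removed by acid/silane in step 8.

Step 7
Reactants: 9; 12
Product: 13, (2S,3S)-4-[4-(benzyloxy)-3-methoxyphenyl]-1-{3,5-dimethoxy-4-[(4-methoxybenzyl)oxy]phenyl}-2,3-dimethylbutan-1-one
Conditions: 12, n-BuLi, THF, −78 °C; then 9, −78→−20 °C; cold aq. NH4Cl
Reagents that add atoms: aryl bromide 12 (as its aryllithium), COc1ccc(COc2c(OC)cc(Br)cc2OC)cc1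
Why: Weinreb ketone synthesis—the chelated tetrahedral intermediate prevents over-addition and keeps the α-centre non-enolised until quench.

Step 8
Reactants: 13
Product: 14, 4-{(2R,3S)-4-[4-(benzyloxy)-3-methoxyphenyl]-2,3-dimethylbutyl}-2,6-dimethoxyphenol
Conditions: Et3SiH (6 equiv), TFA/CH2Cl2, 0 °C→rt
Reagents that add atoms: none
Why: One ionic-hydrogenation operation deoxygenates the ketone and cleaves the PMB ether (silane scavenges the PMB cation), unveiling only the ring-B phenol while the ring-A benzyl ether stays.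

Step 9
Reactants: 14; 15, methyl (R)-lactate
Product: 16, methyl (2S)-2-(4-{(2R,3S)-4-[4-(benzyloxy)-3-methoxyphenyl]-2,3-dimethylbutyl}-2,6-dimethoxyphenoxy)propanoate
Conditions: PPh3, DIAD, THF, 0 °C→rt
Reagents that add atoms: methyl (R)-lactate, C[C@@H](O)C(=O)OC
Why: Mitsunobu etherification proceeds by SN2 inversion at the lactate carbon, converting (R)-lactate into the (S)-aryl ether (C8'').

Step 10
Reactants: 16; 8, N,O-dimethylhydroxylamine hydrochloride
Product: 17, (2S)-2-(4-{(2R,3S)-4-[4-(benzyloxy)-3-methoxyphenyl]-2,3-dimethylbutyl}-2,6-dimethoxyphenoxy)-N-methoxy-N-methylpropanamide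
Conditions: MeNHOMe·HCl, i-PrMgCl, THF, −20 °C
Reagents that add atoms: N,O-dimethylhydroxylamine hydrochloride, CNOC.Cl
Why: Low-temperature Weinreb aminolysis of the α-aryloxy ester occurs without racemising C8''.

Step 11
Reactants: 17; 5, 1-(benzyloxy)-4-bromo-2-methoxybenzene
Product: 18, (2S)-1-[4-(benzyloxy)-3-methoxyphenyl]-2-(4-{(2R,3S)-4-[4-(benzyloxy)-3-methoxyphenyl]-2,3-dimethylbutyl}-2,6-dimethoxyphenoxy)propan-1-one
Conditions: ArMgBr (from 5, Mg, THF; 2.5 equiv), THF, 0 °C; cold aq. NH4Cl; use crude, no basic media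
Reagents that add atoms: aryl bromide 5 (as its Grignard reagent), COc1cc(Br)ccc1OCc1ccccc1
Why: Weinreb ketone synthesis installs ring C; the ketone is released only on neutral quench, so the labile α-aryloxy centre is preserved.

Step 12
Reactants: 18
Product: 19, (1S,2S)-1-[4-(benzyloxy)-3-methoxyphenyl]-2-(4-{(2R,3S)-4-[4-(benzyloxy)-3-methoxyphenyl]-2,3-dimethylbutyl}-2,6-dimethoxyphenoxy)propan-1-ol (threo)
Conditions: K-Selectride, THF, −78 °C; separate any erythro isomer by chromatography
Reagents that add atoms: none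
Why: A bulky, non-chelating hydride follows the polar Felkin–Anh model (aryloxy group anti to the incoming hydride), so the (S)-ketone gives the syn/threo (7''S,8''S) alcohol.

Step 13
Reactants: 19
Product: 20, the target, (7''S,8S,8'R,8''S)-4,4''-dihydroxy-3,3',3'',5'-tetramethoxy-4',8''-oxy-8,8'-sesquineolignan-7''-ol
Conditions: H2 (1 atm), 10 % Pd/C, EtOAc/MeOH, rt, neutral, monitored
Reagents that add atoms: none
Why: Neutral hydrogenolysis cleaves the two aryl benzyl ethers much faster than the secondary benzylic C–OH or the alkyl aryl ether, leaving all four stereocentres untouched.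

**Compound list**

1 | meso-2,3-dimethylsuccinic acid | OC(=O)[C@H](C)[C@H](C)C(=O)O | starting material
2 | cis-3,4-dimethyloxolane-2,5-dione | O=C1[C@H](C)[C@H](C)C(=O)O1 | intermediate
3 | methanol | CO | starting material
4 | (2R,3S)-4-methoxy-2,3-dimethyl-4-oxobutanoic acid | OC(=O)[C@H](C)[C@H](C)C(=O)OC | intermediate
5 | 1-(benzyloxy)-4-bromo-2-methoxybenzene | COc1cc(Br)ccc1OCc1ccccc1 | starting material
6 | methyl (2S,3R)-4-[4-(benzyloxy)-3-methoxyphenyl]-2,3-dimethyl-4-oxobutanoate | COc1cc(C(=O)[C@H](C)[C@H](C)C(=O)OC)ccc1OCc1ccccc1 | intermediate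
7 | methyl (2S,3S)-4-[4-(benzyloxy)-3-methoxyphenyl]-2,3-dimethylbutanoate | COc1cc(C[C@H](C)[C@H](C)C(=O)OC)ccc1OCc1ccccc1 | intermediate
8 | N,O-dimethylhydroxylamine hydrochloride | CNOC.Cl | starting material
9 | (2S,3S)-4-[4-(benzyloxy)-3-methoxyphenyl]-N-methoxy-N,2,3-trimethylbutanamide | COc1cc(C[C@H](C)[C@H](C)C(=O)N(C)OC)ccc1OCc1ccccc1 | intermediate
10 | 4-bromo-2,6-dimethoxyphenol | COc1cc(Br)cc(OC)c1O | starting material
11 | 4-methoxybenzyl chloride | COc1ccc(CCl)cc1 | starting material
12 | 5-bromo-1,3-dimethoxy-2-[(4-methoxybenzyl)oxy]benzene | COc1ccc(COc2c(OC)cc(Br)cc2OC)cc1 | intermediate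
13 | (2S,3S)-4-[4-(benzyloxy)-3-methoxyphenyl]-1-{3,5-dimethoxy-4-[(4-methoxybenzyl)oxy]phenyl}-2,3-dimethylbutan-1-one | COc1cc(C[C@H](C)[C@H](C)C(=O)c2cc(OC)c(OCc3ccc(OC)cc3)c(OC)c2)ccc1OCc1ccccc1 | intermediate
14 | 4-{(2R,3S)-4-[4-(benzyloxy)-3-methoxyphenyl]-2,3-dimethylbutyl}-2,6-dimethoxyphenol | COc1cc(C[C@H](C)[C@H](C)Cc2cc(OC)c(O)c(OC)c2)ccc1OCc1ccccc1 | intermediate
15 | methyl (R)-lactate | C[C@@H](O)C(=O)OC | starting material
16 | methyl (2S)-2-(4-{(2R,3S)-4-[4-(benzyloxy)-3-methoxyphenyl]-2,3-dimethylbutyl}-2,6-dimethoxyphenoxy)propanoate | COc1cc(C[C@H](C)[C@H](C)Cc2cc(OC)c(O[C@@H](C)C(=O)OC)c(OC)c2)ccc1OCc1ccccc1 | intermediate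
17 | (2S)-2-(4-{(2R,3S)-4-[4-(benzyloxy)-3-methoxyphenyl]-2,3-dimethylbutyl}-2,6-dimethoxyphenoxy)-N-methoxy-N-methylpropanamide | COc1cc(C[C@H](C)[C@H](C)Cc2cc(OC)c(O[C@@H](C)C(=O)N(C)OC)c(OC)c2)ccc1OCc1ccccc1 | intermediate
18 | (2S)-1-[4-(benzyloxy)-3-methoxyphenyl]-2-(4-{(2R,3S)-4-[4-(benzyloxy)-3-methoxyphenyl]-2,3-dimethylbutyl}-2,6-dimethoxyphenoxy)propan-1-one | COc1cc(C[C@H](C)[C@H](C)Cc2cc(OC)c(O[C@@H](C)C(=O)c3ccc(OCc4ccccc4)c(OC)c3)c(OC)c2)ccc1OCc1ccccc1 | intermediate
19 | (1S,2S)-1-[4-(benzyloxy)-3-methoxyphenyl]-2-(4-{(2R,3S)-4-[4-(benzyloxy)-3-methoxyphenyl]-2,3-dimethylbutyl}-2,6-dimethoxyphenoxy)propan-1-ol | COc1cc(C[C@H](C)[C@H](C)Cc2cc(OC)c(O[C@@H](C)[C@@H](O)c3ccc(OCc4ccccc4)c(OC)c3)c(OC)c2)ccc1OCc1ccccc1 | intermediate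
20 | (7''S,8S,8'R,8''S)-4,4''-dihydroxy-3,3',3'',5'-tetramethoxy-4',8''-oxy-8,8'-sesquineolignan-7''-ol | COc1cc(C[C@H](C)[C@H](C)Cc2cc(OC)c(O[C@@H](C)[C@@H](O)c3ccc(O)c(OC)c3)c(OC)c2)ccc1O | target

**Step count**
- Total steps: 13.
- Longest linear sequence: 12 (steps 1–5, then 7–13, from meso-2,3-dimethylsuccinic acid); step 6 is a one-step side branch.

**Three steps most likely to fail, with fallbacks**

1. Step 12 (threo selectivity of the ketone reduction, and possible epimerisation of the α-aryloxy ketone beforehand). Fallback: reduce under chelation control (Zn(BH4)2, Et2O) to the erythro (7''R,8''S) alcohol and invert C7'' by Mitsunobu esterification with 4-nitrobenzoic acid followed by K2CO3/MeOH. This sets C7'' by SN2 inversion instead of by hydride facial selectivity.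

2. Steps 7–8 (and 3–4): the α-methyl aryl ketones may epimerise to the threo-dimethyl series, and TFA/Et3SiH may partly debenzylate or lactonise. Fallback: avoid aryl ketones altogether. Reduce the acid of 4 (BH3·SMe2) to the primary alcohol, convert to the iodide, and form each ArCH2 bond by sp3–sp2 Negishi coupling of the alkylzinc iodide with the aryl bromide (Pd/SPhos); repeat at the ester end after reduction. No enolisable stereocentre is ever generated.

3. Step 9 (Mitsunobu on a hindered 2,6-dimethoxyphenol; low conversion or elimination of the lactate). Fallback: O-alkylate 14 (Cs2CO3, DMF) with racemic 2-bromo-1-[4-(benzyloxy)-3-methoxyphenyl]propan-1-one and set C7'' and C8'' together by dynamic-kinetic asymmetric transfer hydrogenation (Ru–TsDPEN, HCO2H/Et3N). This also removes steps 10–11.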